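**Plan**

1. Numbering and cuts: left oxepane O, C2–C7; left cyclohexane C6–C11; bridge C12–C13; right cyclohexane C14–C19; right oxepane C18–C23, O; β is the ring face of the angular methyls on C6 and C19. Working backwards, the three acetates and the C22 silyl ether come off, the C10–CH3 bond is cut to a C10 ketone, the C15–O/C16–H pair goes back to a C15=C16 alkene, carboxyl groups are put back on C12 and C13, and C11–C12 and C13–C14 are cut together.
2. Enabling feature: C12–C13 is the CH2–CH2 of a succinate, and the hindered methines C11 and C14 each lie at the far end of a ring allyl unit (C9–C10=C11, C16–C15=C14) from a ring carbinol (C9, C16). A mixed succinate diester of two cyclohexenols can therefore make both ring–bridge bonds by two [3,3] shifts.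
3. Forward order: in each half the oxepane and the cyclohexanone ring form together in one epoxide-opening cascade of geranylacetone diepoxide (step 3), which fixes the trans ring fusion and the oxepane regiochemistry in one operation. One bicyclic ketone is taken to both cyclohexenols (C10 methoxymethyl enol ether on the left, C15 methyl on the right). The halves are joined through the succinate (steps 11–13) and then at C11–C12 and C13–C14 in the key step, which closes no ring.
4. Stereochemistry: C3, C6, C7 (and C22, C19, C18) come from the Shi epoxidation and the anti course of the cascade. The C9 and C16 carbinols come from α-face Rubottom oxidation followed by Mitsunobu inversion to β. C11 and C14 follow by suprafacial transfer from them. C10 is set by equatorial methyl addition to the ketone, C15 by α-epoxidation and hydride opening.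

Key step: step 14

Remark on the chemistry: the epoxidation ketone is assumed to be the enantiomer of the fructose-derived Shi ketone, the one that should give (S)-configured epoxides on both alkenes. C12 and C13 are left undefined in 20–23 and disappear in step 16.

**Route**

Step 1
Reactants: 1 geranylacetone
Product: 2 (5S,6S,9S)-5,6:9,10-diepoxy-6,10-dimethylundecan-2-one
Conditions: ent-Shi ketone (0.6 equiv), Oxone (2KHSO5·KHSO4·K2SO4), K2CO3, Bu4NHSO4, MeCN/dimethoxymethane/aq. Na2B4O7 buffer, 0 °C
Reagents that add atoms: potassium peroxymonosulfate KHSO5, [K+].[O-]S(=O)(=O)OO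
Why: Shi asymmetric epoxidation, in which the chiral dioxirane formed from the ketone and KHSO5 transfers oxygen to both trisubstituted alkenes through a spiro transition state, so that the chosen ketone enantiomer sets C3, C6 and C7 (C9, C6 and C5 of the undecanone) all (S) while the methyl ketone stays untouched at pH 10.5.

Step 2
Reactants: 2 (5S,6S,9S)-5,6:9,10-diepoxy-6,10-dimethylundecan-2-one
Product: 3 terminal tert-butyldimethylsilyl enol ether of 2 (CH2=C(OTBS)– at the former methyl ketone)
Conditions: LDA, THF, −78 °C; then TBSCl, HMPA, −78 → 0 °C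
Reagents that add atoms: tert-butyldimethylsilyl chloride, CC(C)(C)[Si](C)(C)Cl
Why: Kinetic deprotonation of a methyl ketone with LDA at −78 °C takes place at the methyl group and O-silylation gives the terminal enol silane, the epoxides being inert to the amide base at this temperature and no stereocentre being formed.

Step 3
Reactants: 3 terminal tert-butyldimethylsilyl enol ether of 2
Product: 4 (3S,5aS,9aS)-3-(tert-butyldimethylsilyloxy)-2,2,5a-trimethyloctahydro-1-benzoxepin-7(2H)-one (plan numbering: 3-OTBS, trans-fused at C6/C7, C10 ketone)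
Conditions: TBSOTf (1.1 equiv), 2,6-di-tert-butyl-4-methylpyridine, CH2Cl2, −78 °C
Reagents that add atoms: none
Why: Epoxide-opening cascade (tandem oxa- and carbacyclisation of a 1,5-diepoxide ended by an enol silane), in which silylation of the terminal epoxide lets the C6–C7 epoxide oxygen attack the tertiary C2 to close the oxepane with C3–O retained, the epoxonium ion is then opened at tertiary C6 by the enol silane carbon C11 with inversion to close the six-membered ring, the trans epoxide geometry thus becomes the trans ring fusion (C6 methyl β-axial, C7–O β-equatorial), and the enol ether silyl group is returned as TBSOTf so that the step is a net isomerisation with the silyl group on the C3 oxygen.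

Step 4
Reactants: 4 bicyclic C10 ketone
Product: 7 9α-(triethylsilyloxy) derivative of 4 (axial OSiEt3 on C9), via triethylsilyl enol ether 5 (not isolated), via silyloxy epoxide 6 (not isolated)
Conditions: LDA, THF, −78 °C; TESCl, Et3N, −78 → 0 °C; volatiles removed; DMDO, acetone/CH2Cl2, −40 °C → rt
Reagents that add atoms: triethylsilyl chloride, CC[Si](Cl)(CC)CC; dimethyldioxirane, CC1(C)OO1
Why: Rubottom oxidation, in which LDA removes the unhindered C9 proton in preference to the neopentyl C11 proton, the enol silane is epoxidised on the α face because the β face is screened by the axial C6 methyl, and 1,4-silyl migration in the silyloxy epoxide gives the 9α (axial) silyloxy ketone.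

Step 5
Reactants: 7 9α-(triethylsilyloxy) ketone
Product: 8 C10 methoxymethyl enol ether of 7 (C10(OCH2OCH3)=C11, 9α-OSiEt3, 3-OTBS)
Conditions: KHMDS, THF/DMPU, −78 °C; MOMCl, −78 → −20 °C
Reagents that add atoms: chloromethyl methyl ether, COCCl
Why: Kinetic enolate O-alkylation, in which the equatorial C9 hydrogen is not aligned with the carbonyl π system so that KHMDS can only remove the axial C11 hydrogen, and the potassium enolate is trapped on oxygen by the hard electrophile MOMCl (C-alkylation at neopentyl C11 is disfavoured) to give the enol ether that later unmasks the C10 ketone.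

Step 6
Reactants: 8 C10 methoxymethyl enol ether
Product: 9 left cyclohexenol (3,9α-diol with C10(OCH2OCH3)=C11)
Conditions: TBAF, THF, 45 °C
Reagents that add atoms: none
Why: Fluoride-mediated desilylation cleaves both silyl ethers while the alkyl enol ether is inert to fluoride and base, which frees the allylic 9α-alcohol for esterification and leaves the hindered C3 alcohol free until step 20.

Step 7
Reactants: 7 9α-(triethylsilyloxy) ketone (right series: C9, C10, C11, C3 become C16, C15, C14, C22)
Product: 10 C15 enol triflate (C14=C15, 16α-OSiEt3, 22-OTBS)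
Conditions: KHMDS, THF, −78 °C; PhNTf2, −78 → 0 °C
Reagents that add atoms: N-phenylbis(trifluoromethanesulfonimide), O=S(=O)(N(c1ccccc1)S(=O)(=O)C(F)(F)F)C(F)(F)F
Why: Enol triflate formation from the same regiodefined potassium enolate (loss of the axial C14 hydrogen, the C16 hydrogen being equatorial), trapped on oxygen by PhNTf2.

Step 8
Reactants: 10 C15 enol triflate
Product: 11 15-methyl C14=C15 alkene (16α-OSiEt3, 22-OTBS)
Conditions: MeMgBr, Fe(acac)3 (5 mol %), THF/NMP, −20 °C
Reagents that add atoms: methylmagnesium bromide, C[Mg]Br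
Why: Iron-catalysed Kumada-type cross-coupling of an alkenyl triflate with MeMgBr replaces the triflate by methyl without moving the alkene, silyl ethers being inert.

Step 9
Reactants: 11 15-methyl C14=C15 alkene
Product: 12 right cyclohexenol (16α-OH, 15-methyl C14=C15, 22-OTBS)
Conditions: PPTS, MeOH, 0 °C → rt
Reagents that add atoms: none
Why: Acid-catalysed methanolysis removes the triethylsilyl ether selectively because the tert-butyldimethylsilyl ether next to the quaternary C23 cleaves far more slowly, and C16 keeps its α configuration.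

Step 10
Reactants: 13 succinic anhydride; 14 2,2,2-trichloroethanol
Product: 15 4-oxo-4-(2,2,2-trichloroethoxy)butanoic acid
Conditions: DMAP (cat.), Et3N, toluene, 80 °C; aq. HCl work-up
Reagents that add atoms: none
Why: DMAP-catalysed alcoholysis of a cyclic anhydride stops cleanly at the monoester because the carboxylate formed does not react further.

Step 11
Reactants: 12 right cyclohexenol; 15 mono(trichloroethyl) succinate
Product: 16 16β-yl 2,2,2-trichloroethyl succinate of the right half
Conditions: PPh3, DIAD, THF, 0 °C → rt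
Reagents that add atoms: none
Why: Mitsunobu esterification, in which the pseudoaxial 16α-alcohol is activated as its oxyphosphonium ion and displaced by the carboxylate with SN2 inversion, sets the 16β ester needed for delivery to the β face of C14 (attack at the neopentyl C14 is not expected).

Step 12
Reactants: 16 16β-yl trichloroethyl succinate
Product: 17 16β-yl hydrogen succinate of the right half
Conditions: Zn dust, AcOH/THF, rt
Reagents that add atoms: none
Why: Zinc cleaves the trichloroethyl ester by reductive β-elimination (loss of 1,1-dichloroethene), a standard deprotection that leaves the allylic ester, the alkene and the silyl ether untouched.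

Step 13
Reactants: 17 right hemisuccinate; 9 left cyclohexenol
Product: 18 mixed succinate diester (9β-yl ester of the left 10-methoxymethoxy cyclohexenol, 16β-yl ester of the right 15-methyl cyclohexenol, 3-OH, 22-OTBS)
Conditions: PPh3, DIAD, toluene, 0 °C → rt (17 added last)
Reagents that add atoms: none
Why: Mitsunobu esterification with SN2 inversion turns the 9α-alcohol into the 9β ester, the C3 alcohol next to the quaternary C2 being too hindered to be activated and the late addition of the acid keeping the enol ether from long contact with free acid.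

Step 14
Reactants: 18 mixed succinate diester
Product: 21 C12,C13-dicarboxylic acid with both ring–bridge bonds (C9=C10 methoxymethyl enol ether; C15=C16; 3-OH; 22-OTBS), via bis(silyl ketene acetal) 19 (not isolated), via bis(trimethylsilyl) ester 20 (not isolated)
Conditions: TMSCl/Et3N (premixed), LiHMDS (5 equiv), THF, −78 °C → rt; then toluene, 95 °C; K2CO3, MeOH/H2O; citric acid to pH 5
Reagents that add atoms: none
Why: Enolisation of both ester groups in the presence of TMSCl gives the bis(silyl ketene acetal) 19, whose ketene acetal carbons C12 and C13 each face C11 or C14 across O–C9–C10=C11 and O–C16–C15=C14, so two successive concerted [3,3] shifts form C12–C11 and C13–C14 and move the ring alkenes to C9=C10 and C15=C16; no ring is closed. The closest known reaction is the Ireland–Claisen rearrangement of cyclohex-2-enyl esters with 1,3-chirality transfer, applied here at both ester groups of one succinate. Each shift is suprafacial on its ring allyl unit, so carbon arrives on the face that carried the ester oxygen: the 9β and 16β esters fix C11 and C14 with the bridge β, cis to the angular methyls, a face that an external reagent could not approach. The β C–O bonds are pseudoequatorial in the locked half-chairs, so the shifts must pass through boat-like ring conformers, which is the reason for heating. The step needs the rearrangements to outrun loss of the ketene acetals; this is secured by the internal TMSCl quench, by an alkyl enol ether that cannot pass its group to a neighbouring oxygen, and by the absence of any other allylic terminus. C12 and C13 form as mixtures and are erased in step 16.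

Step 15
Reactants: 21 C12,C13-dicarboxylic acid
Product: 22 10-keto C12,C13-dicarboxylic acid
Conditions: 0.5 M HCl, THF, 0 °C → rt
Reagents that add atoms: none
Why: Acid hydrolysis of the enol ether (protonation at C9, then loss of the methoxymethyl group as formaldehyde and methanol) unmasks the C10 ketone under conditions too mild to cleave the hindered silyl ether, to epimerise C11 or to lactonise the acids onto the C15=C16 alkene.

Step 16
Reactants: 22 10-keto diacid
Product: 24 C10 ketone with the CH2–CH2 bridge (C15=C16, 3-OH, 22-OTBS), via bis(thiohydroxamate) ester 23 (not isolated)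
Conditions: 2-mercaptopyridine N-oxide, DCC, DMAP (cat.), CH2Cl2, 0 °C → rt, dark; then t-BuSH, hν (tungsten lamp), toluene, rt
Reagents that add atoms: none
Why: Barton reductive decarboxylation, in which both carboxyl groups become O-acyl thiohydroxamates (any cyclic anhydride formed on the way is reopened by the thiohydroxamate) and the radical chain with t-BuSH replaces each carboxyl by hydrogen, the secondary C12 and C13 radicals being reduced much faster than they can add to the ketone or the trisubstituted alkene.

Step 17
Reactants: 24 C10 ketone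
Product: 25 10β-hydroxy-10α-methyl compound (axial tertiary alcohol)
Conditions: MeMgBr, CeCl3, THF, −78 → 0 °C
Reagents that add atoms: methylmagnesium bromide, C[Mg]Br
Why: Organocerium 1,2-addition, in which the axial approach to C10 is blocked by the syn-axial C6 methyl so that methyl enters equatorially (α) and the tertiary alcohol is axial (β), while the weakly basic reagent avoids enolisation and epimerisation at C11.

Step 18
Reactants: 25 10β-hydroxy-10α-methyl compound
Product: 26 15α,16α-epoxide
Conditions: mCPBA, NaHCO3, CH2Cl2, 0 °C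
Reagents that add atoms: 3-chloroperoxybenzoic acid, OOC(=O)c1cccc(Cl)c1
Why: Prilezhaev epoxidation of the only alkene left, with the peracid approaching C15=C16 from the α face, anti to the axial C19 methyl, which sets the C15–O bond α.

Step 19
Reactants: 26 15α,16α-epoxide
Product: 27 3,10,15-triol (15α-OH equatorial, 15β-methyl axial, 22-OTBS)
Conditions: LiEt3BH, THF, 0 → 60 °C
Reagents that add atoms: none
Why: SN2 hydride opening of the trisubstituted epoxide by LiEt3BH takes place at the secondary C16 from the β face, which leaves the oxygen on tertiary C15 with its α (equatorial) configuration and the methyl axial.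

Step 20
Reactants: 27 3,10,15-triol
Product: 28 3,10,15-triacetate 22-silyl ether
Conditions: Ac2O (excess), DMAP, Et3N, toluene, 80 °C
Reagents that add atoms: acetic anhydride, CC(=O)OC(C)=O
Why: DMAP-catalysed (Steglich-type) acetylation with excess anhydride at raised temperature acylates the secondary C3 alcohol and both tertiary alcohols without touching the silyl ether or any stereocentre.

Step 21
Reactants: 28 triacetate silyl ether
Product: 29 CNP0169816.1
Conditions: HF·pyridine, THF/pyridine, 0 °C → rt
Reagents that add atoms: none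
Why: Fluoride-mediated desilylation under buffered, weakly acidic conditions removes the hindered silyl ether without acyl migration or loss of the tertiary acetates.

**Compound list**

1 | geranylacetone, (E)-6,10-dimethylundeca-5,9-dien-2-one | CC(=O)CC/C=C(\C)CCC=C(C)C | starting material
2 | (5S,6S,9S)-5,6:9,10-diepoxy-6,10-dimethylundecan-2-one | CC(=O)CC[C@@H]1O[C@@]1(C)CC[C@@H]1OC1(C)C | intermediate
3 | terminal tert-butyldimethylsilyl enol ether of 2 | C=C(O[Si](C)(C)C(C)(C)C)CC[C@@H]1O[C@@]1(C)CC[C@@H]1OC1(C)C | intermediate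
4 | (3S,5aS,9aS)-3-(tert-butyldimethylsilyloxy)-2,2,5a-trimethyloctahydro-1-benzoxepin-7(2H)-one (trans-fused, C6 methyl β, C7–O β, C10 ketone) | CC(C)(C)[Si](C)(C)O[C@H]1CC[C@]2(C)[C@H](CCC(=O)C2)OC1(C)C | intermediate
5 | C9=C10 triethylsilyl enol ether of 4 | CC(C)(C)[Si](C)(C)O[C@H]1CC[C@]2(C)[C@H](CC=C(O[Si](CC)(CC)CC)C2)OC1(C)C | intermediate
6 | 9α,10α-epoxide of 5 (10-triethylsilyloxy) | CC(C)(C)[Si](C)(C)O[C@H]1CC[C@]2(C)[C@H](C[C@@H]3O[C@]3(O[Si](CC)(CC)CC)C2)OC1(C)C | intermediate
7 | 9α-(triethylsilyloxy) derivative of ketone 4 (OSiEt3 axial) | CC(C)(C)[Si](C)(C)O[C@H]1CC[C@]2(C)[C@H](C[C@H](O[Si](CC)(CC)CC)C(=O)C2)OC1(C)C | intermediate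
8 | C10 methoxymethyl enol ether of 7 (C10=C11, 9α-OSiEt3, 3-OTBS) | CC(C)(C)[Si](C)(C)O[C@H]1CC[C@]2(C)[C@H](C[C@H](O[Si](CC)(CC)CC)C(OCOC)=C2)OC1(C)C | intermediate
9 | left cyclohexenol: 3,9α-diol with C10(OCH2OCH3)=C11 | O[C@H]1CC[C@]2(C)[C@H](C[C@H](O)C(OCOC)=C2)OC1(C)C | intermediate
10 | right series: C15 enol triflate (C14=C15), 16α-OSiEt3, 22-OTBS | CC(C)(C)[Si](C)(C)O[C@H]1CC[C@]2(C)[C@H](C[C@H](O[Si](CC)(CC)CC)C(OS(=O)(=O)C(F)(F)F)=C2)OC1(C)C | intermediate
11 | right series: 15-methyl C14=C15 alkene, 16α-OSiEt3, 22-OTBS | CC(C)(C)[Si](C)(C)O[C@H]1CC[C@]2(C)[C@H](C[C@H](O[Si](CC)(CC)CC)C(C)=C2)OC1(C)C | intermediate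
12 | right cyclohexenol: 16α-OH, 15-methyl C14=C15, 22-OTBS | CC(C)(C)[Si](C)(C)O[C@H]1CC[C@]2(C)[C@H](C[C@H](O)C(C)=C2)OC1(C)C | intermediate
13 | succinic anhydride | O=C1CCC(=O)O1 | starting material
14 | 2,2,2-trichloroethanol | OCC(Cl)(Cl)Cl | starting material
15 | 4-oxo-4-(2,2,2-trichloroethoxy)butanoic acid | OC(=O)CCC(=O)OCC(Cl)(Cl)Cl | intermediate
16 | right half 16β-yl 2,2,2-trichloroethyl succinate | CC(C)(C)[Si](C)(C)O[C@H]1CC[C@]2(C)[C@H](C[C@@H](OC(=O)CCC(=O)OCC(Cl)(Cl)Cl)C(C)=C2)OC1(C)C | intermediate
17 | right half 16β-yl hydrogen succinate | CC(C)(C)[Si](C)(C)O[C@H]1CC[C@]2(C)[C@H](C[C@@H](OC(=O)CCC(=O)O)C(C)=C2)OC1(C)C | intermediate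
18 | mixed succinate diester: left 9β-yl (C10 methoxymethyl enol ether, 3-OH), right 16β-yl (15-methyl, 22-OTBS) | O[C@H]1CC[C@]2(C)[C@H](C[C@@H](OC(=O)CCC(=O)O[C@@H]3C[C@@H]4OC(C)(C)[C@@H](O[Si](C)(C)C(C)(C)C)CC[C@@]4(C)C=C3C)C(OCOC)=C2)OC1(C)C | intermediate
19 | bis(trimethylsilyl ketene acetal) of 18, 3-O-trimethylsilyl | C[Si](C)(C)O[C@H]1CC[C@]2(C)[C@H](C[C@@H](OC(O[Si](C)(C)C)=CC=C(O[Si](C)(C)C)O[C@@H]3C[C@@H]4OC(C)(C)[C@@H](O[Si](C)(C)C(C)(C)C)CC[C@@]4(C)C=C3C)C(OCOC)=C2)OC1(C)C | intermediate
20 | bis(trimethylsilyl) ester of 21, 3-O-trimethylsilyl | C[Si](C)(C)O[C@H]1CC[C@]2(C)[C@H](CC=C(OCOC)[C@H]2C(C(=O)O[Si](C)(C)C)C(C(=O)O[Si](C)(C)C)[C@H]2[C@]3(C)CC[C@H](O[Si](C)(C)C(C)(C)C)C(C)(C)O[C@H]3CC=C2C)OC1(C)C | intermediate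
21 | bridged C12,C13-dicarboxylic acid (C11 and C14 bridge bonds β; C9=C10 methoxymethyl enol ether; C15=C16; 3-OH; 22-OTBS) | O[C@H]1CC[C@]2(C)[C@H](CC=C(OCOC)[C@H]2C(C(=O)O)C(C(=O)O)[C@H]2[C@]3(C)CC[C@H](O[Si](C)(C)C(C)(C)C)C(C)(C)O[C@H]3CC=C2C)OC1(C)C | intermediate
22 | 10-keto C12,C13-dicarboxylic acid | O[C@H]1CC[C@]2(C)[C@H](CCC(=O)[C@H]2C(C(=O)O)C(C(=O)O)[C@H]2[C@]3(C)CC[C@H](O[Si](C)(C)C(C)(C)C)C(C)(C)O[C@H]3CC=C2C)OC1(C)C | intermediate
23 | bis(2-thioxopyridin-1(2H)-yl) ester of 22 | O[C@H]1CC[C@]2(C)[C@H](CCC(=O)[C@H]2C(C(=O)On4ccccc4=S)C(C(=O)On5ccccc5=S)[C@H]2[C@]3(C)CC[C@H](O[Si](C)(C)C(C)(C)C)C(C)(C)O[C@H]3CC=C2C)OC1(C)C | intermediate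
24 | C10 ketone with CH2–CH2 bridge (C15=C16, 3-OH, 22-OTBS) | O[C@H]1CC[C@]2(C)[C@H](CCC(=O)[C@H]2CC[C@H]2[C@]3(C)CC[C@H](O[Si](C)(C)C(C)(C)C)C(C)(C)O[C@H]3CC=C2C)OC1(C)C | intermediate
25 | 10β-hydroxy-10α-methyl compound (C15=C16, 3-OH, 22-OTBS) | O[C@H]1CC[C@]2(C)[C@H](CC[C@@](C)(O)[C@H]2CC[C@H]2[C@]3(C)CC[C@H](O[Si](C)(C)C(C)(C)C)C(C)(C)O[C@H]3CC=C2C)OC1(C)C | intermediate
26 | 15α,16α-epoxide of 25 | O[C@H]1CC[C@]2(C)[C@H](CC[C@@](C)(O)[C@H]2CC[C@H]2[C@]3(C)CC[C@H](O[Si](C)(C)C(C)(C)C)C(C)(C)O[C@H]3C[C@@H]4O[C@]24C)OC1(C)C | intermediate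
27 | 3,10β,15α-triol, 22-OTBS | O[C@H]1CC[C@]2(C)[C@H](CC[C@@](C)(O)[C@H]2CC[C@H]2[C@]3(C)CC[C@H](O[Si](C)(C)C(C)(C)C)C(C)(C)O[C@H]3CC[C@]2(C)O)OC1(C)C | intermediate
28 | 3,10,15-triacetate, 22-OTBS | CC(=O)O[C@H]1CC[C@]2(C)[C@H](CC[C@@](C)(OC(C)=O)[C@H]2CC[C@H]2[C@]3(C)CC[C@H](O[Si](C)(C)C(C)(C)C)C(C)(C)O[C@H]3CC[C@]2(C)OC(C)=O)OC1(C)C | intermediate
29 | CNP0169816.1 | CC(=O)O[C@H]1CC[C@]2(C)[C@H](CC[C@@](C)(OC(C)=O)[C@H]2CC[C@H]2[C@]3(C)CC[C@H](O)C(C)(C)O[C@H]3CC[C@]2(C)OC(C)=O)OC1(C)C | target

**Step count and risks**

Total step count: 21. Longest linear sequence: 18 steps (1, 2, 3, 4, 7, 8, 9, 11, 12, 13, 14, 15, 16, 17, 18, 19, 20, 21).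

Step 14. What may go wrong: both shifts take place at neopentyl termini through boat-like ring conformers, so the second rearrangement may lag until the silyl ketene acetals have decayed (C-silylation, fragmentation to ketene), and the material stalls after one C–C bond. The fallback sets out from 17 and 9 and returns at 24; it makes the two bonds in separate, single Ireland–Claisen rearrangements. Acid 17 is methylated (TMSCHN2, MeOH/toluene) to the methyl succinate F1. Enolisation with LiHMDS and TMSCl/Et3N followed by heating rearranges only the cyclohexenyl ester arm (the methyl ester arm returns on work-up) and gives the C13 acid F2, in which C13–C14 is in place. Barton decarboxylation gives the methyl propanoate F3, LiOH gives the propanoic acid F4, and Mitsunobu esterification with 9 gives the 9β-ester F5. A second Ireland–Claisen rearrangement forms C11–C12 in the C12 acid F6. Dilute HCl gives the keto acid F7, and Barton decarboxylation of F7 gives 24.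

Step 16. What may go wrong: once one carboxyl is activated, ring closure to the five-membered anhydride can outpace activation of the second, so that decarboxylation stops after one carboxyl. The fallback sets out from 22 and returns at 24, and uses no acyl activation. The dicarboxylate of 22 (Cs2CO3) is oxidised by an excited photocatalyst ([Ir(dF(CF3)ppy)2(dtbbpy)]PF6, blue LEDs, MeCN/H2O), and the alkyl radicals left after loss of CO2 are reduced by a catalytic thiol (2,4,6-triisopropylbenzenethiol). This known photocatalytic hydrodecarboxylation should give 24 directly, and no new compound arises.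

Step 7. What may go wrong: deprotonation at the neopentyl C14, whose axial hydrogen is syn to the axial silyloxy group, may be slow enough for enolisation towards C16 or silyl migration to compete, which erodes the position of the enol triflate. The fallback sets out from 7 and returns at 11; it makes the alkene by addition and elimination, not through an enolate. MeMgBr/CeCl3 adds equatorially to the ketone of 7 and gives the axial tertiary alcohol F8. SOCl2/pyridine then removes the hydroxyl in an anti elimination with the axial C14 hydrogen (the C16 hydrogen is equatorial), which gives 11.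

**Further compounds**

F1 | step 14 | methyl ester of 17 (right half 16β-yl methyl succinate) | CC(C)(C)[Si](C)(C)O[C@H]1CC[C@]2(C)[C@H](C[C@@H](OC(=O)CCC(=O)OC)C(C)=C2)OC1(C)C
F2 | step 14 | right half with C14β–C13 bond: C13 carboxylic acid, C12 methyl ester, C15=C16 | CC(C)(C)[Si](C)(C)O[C@H]1CC[C@]2(C)[C@H](CC=C(C)[C@H]2C(C(=O)O)CC(=O)OC)OC1(C)C
F3 | step 14 | methyl 3-(right bicycle C14β-yl)propanoate | CC(C)(C)[Si](C)(C)O[C@H]1CC[C@]2(C)[C@H](CC=C(C)[C@H]2CCC(=O)OC)OC1(C)C
F4 | step 14 | 3-(right bicycle C14β-yl)propanoic acid | CC(C)(C)[Si](C)(C)O[C@H]1CC[C@]2(C)[C@H](CC=C(C)[C@H]2CCC(=O)O)OC1(C)C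
F5 | step 14 | 9β-yl ester of F4 with the left cyclohexenol 9 | O[C@H]1CC[C@]2(C)[C@H](C[C@@H](OC(=O)CC[C@H]3[C@]4(C)CC[C@H](O[Si](C)(C)C(C)(C)C)C(C)(C)O[C@H]4CC=C3C)C(OCOC)=C2)OC1(C)C
F6 | step 14 | bridged C12 carboxylic acid with C9=C10 methoxymethyl enol ether and C15=C16 | O[C@H]1CC[C@]2(C)[C@H](CC=C(OCOC)[C@H]2C(C(=O)O)C[C@H]2[C@]3(C)CC[C@H](O[Si](C)(C)C(C)(C)C)C(C)(C)O[C@H]3CC=C2C)OC1(C)C
F7 | step 14 | bridged 10-keto C12 carboxylic acid | O[C@H]1CC[C@]2(C)[C@H](CCC(=O)[C@H]2C(C(=O)O)C[C@H]2[C@]3(C)CC[C@H](O[Si](C)(C)C(C)(C)C)C(C)(C)O[C@H]3CC=C2C)OC1(C)C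
F0 | step 16 | none | none
F8 | step 7 | right series 15β-hydroxy-15α-methyl-16α-(triethylsilyloxy) tertiary alcohol from 7 | CC(C)(C)[Si](C)(C)O[C@H]1CC[C@]2(C)[C@H](C[C@H](O[Si](CC)(CC)CC)[C@@](C)(O)C2)OC1(C)C
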